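**Plan**
- Retrosynthesis (furan-2(5H)-one numbered O1, C2–C5; side chain C1′–C9′ on C5): first the silyl groups and the C3′–CH2OH bond are removed (Stille) to give a (Z)-vinyl iodide; then the butenolide is opened at C3=C4 and O1–C2 (intramolecular Horner–Wadsworth–Emmons of a phosphonoacetate); then the C3′–C4′ bond between the vinylic carbon and the homoallylic CH2 is cut, giving a C16 homoallyl iodide and a five-membered cyclic enol ether.
- Enabling feature: O1 stands γ to the vinylic carbon C3′ (O1–C5–C1′–C2′=C3′). Closing these five atoms to a 2,3-dihydrofuran makes O1 a ring-bound leaving group on C3′, so an alkyl group can shift from copper to C3′ with ring opening.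
- Forward order: the left chain is built from dihydro-β-ionone (alkyne, ring enone, carboalumination/ethylene oxide, iodide). The dihydrofuran is made from (R)-glyceraldehyde acetonide and propargyl bromide and is a temporary ring (closed in step 8, opened in step 9 when the halves are joined). The butenolide is the only ring closed afterwards (step 13), followed by CH2OH introduction and deprotection.
- Stereochemistry: ring carbinol (S) from CBS reduction; lactone C5 (S) from Felkin–Anh propargylation, relayed by the glyceraldehyde centre that is later oxidised to a ketone; 6′E from syn-carboalumination; 2′Z from the invertive 1,2-shift on the cyclic enol ether, kept by retentive iodination and Stille coupling.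

Key step: step 9

Remark: organometallic intermediates are drawn as monomers (cuprate 16 as the 1:1 ate complex, although 15 is used in excess); (R)-glyceraldehyde acetonide, diethylphosphonoacetic acid and (tributylstannyl)methanol are taken as commercial.

**Step 1**
Reactants: 1 dihydro-β-ionone [4-(2,6,6-trimethylcyclohex-1-en-1-yl)butan-2-one]
Product: 3 2-(but-3-yn-1-yl)-1,3,3-trimethylcyclohex-1-ene, via enol diethyl phosphate 2 (not isolated)
Conditions: LDA, THF, –78 °C; ClP(O)(OEt)2, –78 °C→rt; LDA (2.3 equiv), THF, –78 °C→rt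
Reagents that add atoms: none
Why: Kinetic deprotonation at the methyl group, O-phosphorylation and E2 elimination of the terminal enol phosphate (methyl ketone to terminal alkyne conversion) should give the alkyne without touching the tetrasubstituted ring alkene.

**Step 2**
Reactants: 3 2-(but-3-yn-1-yl)-1,3,3-trimethylcyclohex-1-ene
Product: 4 3-(but-3-yn-1-yl)-2,4,4-trimethylcyclohex-2-en-1-one
Conditions: CrO3, 3,5-dimethylpyrazole, CH2Cl2, –20 °C
Reagents that add atoms: chromium trioxide, O=[Cr](=O)=O
Why: Allylic oxidation with the chromium trioxide–3,5-dimethylpyrazole complex should attack the ring CH2 next to C(Me)=, the only unhindered allylic methylene (the exocyclic allylic CH2 is shielded by the gem-dimethyl carbon), and give the conjugated enone.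

**Step 3**
Reactants: 4 3-(but-3-yn-1-yl)-2,4,4-trimethylcyclohex-2-en-1-one
Product: 5 (1S)-3-(but-3-yn-1-yl)-2,4,4-trimethylcyclohex-2-en-1-ol
Conditions: (R)-2-methyl-CBS-oxazaborolidine (cat.), catecholborane, toluene, –78 °C
Reagents that add atoms: none
Why: Corey–Bakshi–Shibata reduction, in which the tetrasubstituted alkene arm acts as the large group and the ring CH2 as the small one, so the (R)-catalyst should give the (S)-allylic alcohol, while catecholborane at –78 °C leaves the alkyne alone.

**Step 4**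
Reactants: 5 (1S)-3-(but-3-yn-1-yl)-2,4,4-trimethylcyclohex-2-en-1-ol
Product: 6 tert-butyl{[(1S)-3-(but-3-yn-1-yl)-2,4,4-trimethylcyclohex-2-en-1-yl]oxy}dimethylsilane
Conditions: TBSCl, imidazole, DMF, rt
Reagents that add atoms: tert-butyldimethylsilyl chloride, CC(C)(C)[Si](C)(C)Cl
Why: Standard silylation masks the allylic alcohol for the organoaluminium, organolithium and cuprate steps.

**Step 5**
Reactants: 6 tert-butyl{[(1S)-3-(but-3-yn-1-yl)-2,4,4-trimethylcyclohex-2-en-1-yl]oxy}dimethylsilane
Product: 8 (3E)-6-[(3S)-3-{[tert-butyl(dimethyl)silyl]oxy}-2,6,6-trimethylcyclohex-1-en-1-yl]-4-methylhex-3-en-1-ol, via alkenylalane 7 (not isolated)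
Conditions: Me3Al, Cp2ZrCl2 (cat.), CH2Cl2, 0 °C→rt; n-BuLi, THF/hexane, –78 °C; ethylene oxide, –78→0 °C
Reagents that add atoms: trimethylaluminium, C[Al](C)C; ethylene oxide, C1CO1
Why: Zirconium-catalysed methylalumination (Negishi carboalumination) adds Me and Al syn across the terminal alkyne, and the alanate formed with n-BuLi opens ethylene oxide with retention, which fixes the (E)-trisubstituted alkene.

**Step 6**
Reactants: 8 (3E)-6-[(3S)-3-{[tert-butyl(dimethyl)silyl]oxy}-2,6,6-trimethylcyclohex-1-en-1-yl]-4-methylhex-3-en-1-ol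
Product: 9 tert-butyl({(1S)-3-[(3E)-6-iodo-3-methylhex-3-en-1-yl]-2,4,4-trimethylcyclohex-2-en-1-yl}oxy)dimethylsilane
Conditions: I2, PPh3, imidazole, CH2Cl2, 0 °C
Reagents that add atoms: iodine, II
Why: Appel-type iodination of the primary alcohol proceeds under neutral conditions that the silyl ether and both alkenes tolerate.

**Step 7**
Reactants: 10 (R)-2,2-dimethyl-1,3-dioxolane-4-carbaldehyde [(R)-glyceraldehyde acetonide]; 11 propargyl bromide
Product: 12 (1S)-1-[(4R)-2,2-dimethyl-1,3-dioxolan-4-yl]but-3-yn-1-ol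
Conditions: Zn dust, THF/sat. aq. NH4Cl, 0 °C→rt
Reagents that add atoms: none
Why: Barbier-type propargylation via the allenylzinc should follow Felkin–Anh attack anti to the dioxolane C–O bond and give mainly the anti (1S) adduct, which sets the future lactone stereocentre from the acetonide centre (minor syn isomer removed by chromatography).

**Step 8**
Reactants: 12 (1S)-1-[(4R)-2,2-dimethyl-1,3-dioxolan-4-yl]but-3-yn-1-ol
Product: 13 (4R)-4-[(2S)-2,3-dihydrofuran-2-yl]-2,2-dimethyl-1,3-dioxolane
Conditions: Mo(CO)6 (cat.), Me3NO, Et3N, Et2O, rt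
Reagents that add atoms: none
Why: Molybdenum-vinylidene-mediated cycloisomerisation of a 1-alkyn-4-ol (endo addition of the hydroxyl to the vinylidene carbon) should give the 2,3-dihydrofuran with the carbinol stereocentre untouched.

**Step 9**
Reactants: 9 tert-butyl({(1S)-3-[(3E)-6-iodo-3-methylhex-3-en-1-yl]-2,4,4-trimethylcyclohex-2-en-1-yl}oxy)dimethylsilane; 13 (4R)-4-[(2S)-2,3-dihydrofuran-2-yl]-2,2-dimethyl-1,3-dioxolane
Product: 18 (1S,3Z,7E)-10-[(3S)-3-{[tert-butyl(dimethyl)silyl]oxy}-2,6,6-trimethylcyclohex-1-en-1-yl]-1-[(4R)-2,2-dimethyl-1,3-dioxolan-4-yl]-4-iodo-8-methyldeca-3,7-dien-1-ol, via alkyllithium 14 (not isolated), via lithiated dihydrofuran 15 (not isolated), via mixed cuprate 16 (not isolated), via alkenylcopper alkoxide 17 (not isolated)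
Conditions: 9: t-BuLi (2.1 equiv), Et2O, –78 °C; CuBr·SMe2, Et2O/Me2S, –78→–40 °C; 13 (2 equiv): t-BuLi, THF, –78→0 °C; combine at –78 °C→rt; I2, THF, –78 °C
Reagents that add atoms: iodine, II
Why: The mixed cuprate 16, assembled from the alkylcopper (14 with CuBr·SMe2) and the α-lithiated cyclic enol ether 15, is an alkenyl carbenoid: on warming, the homoallyl ligand shifts from copper to the former C5 of the dihydrofuran and displaces the ring oxygen with inversion at the sp2 carbon, so the ring opens to alkenylcopper 17, in which copper sits where oxygen was (cis to the CH2–CH(OLi) chain) and the new C–C bond is trans to it; iodine then cleaves the C–Cu bond with retention. The closest known reaction type is the 1,2-metallate rearrangement of cuprates derived from 5-lithio-2,3-dihydrofurans followed by electrophilic trapping, related to the alkyl shift in α-haloalkenyl borates. No ring is closed; the dihydrofuran is opened and its oxygen is released as the secondary alkoxide that later becomes the lactone oxygen. No new stereocentre is formed: the C–O bond at the carbinol carbon is never broken, so the (S) centre from step 7 is carried over, and the (Z) geometry of the iodoalkene follows from the cis C–O/C3 relationship enforced by the five-membered ring together with the invertive shift. The selectivities needed are vinylic rather than C2 lithiation, secured because the only other α-oxygenated C–H bonds are unactivated sp3, and transfer of the alkyl rather than an alkenyl ligand, which is inherent because only the alkenyl ligand carries the leaving group, the excess of 15 serving as non-transferred ligand.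

**Step 10**
Reactants: 18 the (Z)-iodo homoallylic alcohol from step 9; 19 diethylphosphonoacetic acid
Product: 20 (1S,3Z,7E)-10-[(3S)-3-{[tert-butyl(dimethyl)silyl]oxy}-2,6,6-trimethylcyclohex-1-en-1-yl]-1-[(4R)-2,2-dimethyl-1,3-dioxolan-4-yl]-4-iodo-8-methyldeca-3,7-dien-1-yl (diethoxyphosphoryl)acetate
Conditions: DCC, DMAP (cat.), CH2Cl2, 0 °C→rt
Reagents that add atoms: none
Why: Steglich esterification caps the liberated secondary alcohol with the two-carbon phosphonate unit that both protects it and later closes the butenolide.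

**Step 11**
Reactants: 20 the phosphonoacetate acetonide
Product: 21 (2R,3S,5Z,9E)-12-[(3S)-3-{[tert-butyl(dimethyl)silyl]oxy}-2,6,6-trimethylcyclohex-1-en-1-yl]-1,2-dihydroxy-6-iodo-10-methyldodeca-5,9-dien-3-yl (diethoxyphosphoryl)acetate
Conditions: CuCl2·2H2O, MeCN, 0 °C→rt
Reagents that add atoms: none
Why: Mild Lewis-acid-assisted hydrolysis of a terminal isopropylidene acetal is a known way to free a 1,2-diol in the presence of silyl ethers and esters.

**Step 12**
Reactants: 21 the diol phosphonoacetate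
Product: 22 (2R,3S,5Z,9E)-1-{[tert-butyl(dimethyl)silyl]oxy}-12-[(3S)-3-{[tert-butyl(dimethyl)silyl]oxy}-2,6,6-trimethylcyclohex-1-en-1-yl]-2-hydroxy-6-iodo-10-methyldodeca-5,9-dien-3-yl (diethoxyphosphoryl)acetate
Conditions: TBSCl, imidazole, CH2Cl2, –20→0 °C
Reagents that add atoms: tert-butyldimethylsilyl chloride, CC(C)(C)[Si](C)(C)Cl
Why: Silylation at low temperature should select the primary over the secondary hydroxyl, leaving only the alcohol that is to become the ketone.

**Step 13**
Reactants: 22 the mono-silylated hydroxy phosphonoacetate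
Product: 24 (5S)-4-({[tert-butyl(dimethyl)silyl]oxy}methyl)-5-[(2Z,6E)-9-[(3S)-3-{[tert-butyl(dimethyl)silyl]oxy}-2,6,6-trimethylcyclohex-1-en-1-yl]-3-iodo-7-methylnona-2,6-dien-1-yl]furan-2(5H)-one, via keto phosphonate 23 (not isolated)
Conditions: Dess–Martin periodinane, pyridine, CH2Cl2, 0 °C→rt; then LiCl, i-Pr2NEt, MeCN, 0 °C→rt
Reagents that add atoms: none
Why: Dess–Martin oxidation gives the α-acyloxy ketone, and intramolecular Horner–Wadsworth–Emmons olefination under Masamune–Roush conditions should close the five-membered butenolide faster than the α-centre can enolise.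

**Step 14**
Reactants: 24 the iodo butenolide; 25 (tributylstannyl)methanol
Product: 26 (5S)-4-({[tert-butyl(dimethyl)silyl]oxy}methyl)-5-[(2Z,6E)-9-[(3S)-3-{[tert-butyl(dimethyl)silyl]oxy}-2,6,6-trimethylcyclohex-1-en-1-yl]-3-(hydroxymethyl)-7-methylnona-2,6-dien-1-yl]furan-2(5H)-one
Conditions: Pd(PPh3)4 (cat.), dioxane, 90 °C
Reagents that add atoms: none
Why: Stille coupling transfers the hydroxymethyl group from tin to the vinyl iodide with retention of alkene geometry, which places CH2OH cis to the lactone-bearing chain.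

**Step 15**
Reactants: 26 the bis-silyl ether
Product: 27 (5S)-4-(hydroxymethyl)-5-[(2Z,6E)-3-(hydroxymethyl)-9-[(3S)-3-hydroxy-2,6,6-trimethylcyclohex-1-en-1-yl]-7-methylnona-2,6-dien-1-yl]furan-2(5H)-one
Conditions: HF·pyridine, pyridine, THF, 0 °C→rt
Reagents that add atoms: none
Why: Buffered fluoride desilylation should free both hydroxyls without base-induced epimerisation at the γ-carbon of the butenolide and without acid-induced ionisation of the ring allylic alcohol.

**Compound list**
1 | dihydro-β-ionone, 4-(2,6,6-trimethylcyclohex-1-en-1-yl)butan-2-one | CC(=O)CCC1=C(C)CCCC1(C)C | starting material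
2 | diethyl 4-(2,6,6-trimethylcyclohex-1-en-1-yl)but-1-en-2-yl phosphate | C=C(CCC1=C(C)CCCC1(C)C)OP(=O)(OCC)OCC | intermediate
3 | 2-(but-3-yn-1-yl)-1,3,3-trimethylcyclohex-1-ene | C#CCCC1=C(C)CCCC1(C)C | intermediate
4 | 3-(but-3-yn-1-yl)-2,4,4-trimethylcyclohex-2-en-1-one | C#CCCC1=C(C)C(=O)CCC1(C)C | intermediate
5 | (1S)-3-(but-3-yn-1-yl)-2,4,4-trimethylcyclohex-2-en-1-ol | CC1=C(CCC#C)C(C)(C)CC[C@@H]1O | intermediate
6 | TBS ether of 5 | CC1=C(CCC#C)C(C)(C)CC[C@@H]1O[Si](C)(C)C(C)(C)C | intermediate
7 | (E)-alkenyl(dimethyl)alane from methylalumination of 6 | CC1=C(CC/C(C)=C/[Al](C)C)C(C)(C)CC[C@@H]1O[Si](C)(C)C(C)(C)C | intermediate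
8 | (3E)-6-[(3S)-3-(TBSO)-2,6,6-trimethylcyclohex-1-en-1-yl]-4-methylhex-3-en-1-ol | CC1=C(CC/C(C)=C/CCO)C(C)(C)CC[C@@H]1O[Si](C)(C)C(C)(C)C | intermediate
9 | (E)-homoallylic iodide from 8 | CC1=C(CC/C(C)=C/CCI)C(C)(C)CC[C@@H]1O[Si](C)(C)C(C)(C)C | intermediate
10 | (R)-2,2-dimethyl-1,3-dioxolane-4-carbaldehyde | O=C[C@H]1COC(C)(C)O1 | starting material
11 | propargyl bromide | C#CCBr | starting material
12 | (1S)-1-[(4R)-2,2-dimethyl-1,3-dioxolan-4-yl]but-3-yn-1-ol | C#CC[C@H](O)[C@H]1COC(C)(C)O1 | intermediate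
13 | (4R)-4-[(2S)-2,3-dihydrofuran-2-yl]-2,2-dimethyl-1,3-dioxolane | C1=CC[C@H](O1)[C@H]2COC(C)(C)O2 | intermediate
14 | homoallyllithium from 9 | CC1=C(CC/C(C)=C/CC[Li])C(C)(C)CC[C@@H]1O[Si](C)(C)C(C)(C)C | intermediate
15 | 5-lithio derivative of 13 | [Li]C1=CC[C@H](O1)[C@H]2COC(C)(C)O2 | intermediate
16 | lithium alkyl(dihydrofuranyl)cuprate (1:1 ate complex) | [Li+].CC1=C(CC/C(C)=C/CC[Cu-]C2=CC[C@H](O2)[C@H]3COC(C)(C)O3)C(C)(C)CC[C@@H]1O[Si](C)(C)C(C)(C)C | intermediate
17 | (Z)-alkenylcopper lithium alkoxide after the 1,2-shift | CC1=C(CC/C(C)=C/CC/C([Cu])=C/C[C@H](O[Li])[C@H]2COC(C)(C)O2)C(C)(C)CC[C@@H]1O[Si](C)(C)C(C)(C)C | intermediate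
18 | (1S,3Z,7E)-iodo dienol with dioxolane and ring TBS ether | CC1=C(CC/C(C)=C/CC/C(I)=C/C[C@H](O)[C@H]2COC(C)(C)O2)C(C)(C)CC[C@@H]1O[Si](C)(C)C(C)(C)C | intermediate
19 | diethylphosphonoacetic acid | OC(=O)CP(=O)(OCC)OCC | starting material
20 | (diethoxyphosphoryl)acetate of 18 | CC1=C(CC/C(C)=C/CC/C(I)=C/C[C@H](OC(=O)CP(=O)(OCC)OCC)[C@H]2COC(C)(C)O2)C(C)(C)CC[C@@H]1O[Si](C)(C)C(C)(C)C | intermediate
21 | (2R,3S)-1,2-diol phosphonoacetate | CC1=C(CC/C(C)=C/CC/C(I)=C/C[C@H](OC(=O)CP(=O)(OCC)OCC)[C@H](O)CO)C(C)(C)CC[C@@H]1O[Si](C)(C)C(C)(C)C | intermediate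
22 | primary TBS ether of 21 | CC1=C(CC/C(C)=C/CC/C(I)=C/C[C@H](OC(=O)CP(=O)(OCC)OCC)[C@H](O)CO[Si](C)(C)C(C)(C)C)C(C)(C)CC[C@@H]1O[Si](C)(C)C(C)(C)C | intermediate
23 | (3S)-2-oxo phosphonoacetate (keto phosphonate) | CC1=C(CC/C(C)=C/CC/C(I)=C/C[C@H](OC(=O)CP(=O)(OCC)OCC)C(=O)CO[Si](C)(C)C(C)(C)C)C(C)(C)CC[C@@H]1O[Si](C)(C)C(C)(C)C | intermediate
24 | (5S)-4-(TBSOCH2)-5-[(2Z,6E)-3-iodo-nonadienyl]furan-2(5H)-one with ring TBS ether | CC1=C(CC/C(C)=C/CC/C(I)=C/C[C@@H]2OC(=O)C=C2CO[Si](C)(C)C(C)(C)C)C(C)(C)CC[C@@H]1O[Si](C)(C)C(C)(C)C | intermediate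
25 | (tributylstannyl)methanol | OC[Sn](CCCC)(CCCC)CCCC | starting material
26 | bis-TBS ether of the target with free vinylic CH2OH | CC1=C(CC/C(C)=C/CC/C(=C/C[C@@H]2OC(=O)C=C2CO[Si](C)(C)C(C)(C)C)CO)C(C)(C)CC[C@@H]1O[Si](C)(C)C(C)(C)C | intermediate
27 | (5S)-4-(hydroxymethyl)-5-[(2Z,6E)-3-(hydroxymethyl)-9-[(3S)-3-hydroxy-2,6,6-trimethylcyclohex-1-en-1-yl]-7-methylnona-2,6-dien-1-yl]furan-2(5H)-one | CC1=C(CC/C(C)=C/CC/C(=C/C[C@@H]2OC(=O)C=C2CO)CO)C(C)(C)CC[C@@H]1O | target

**Count**
Total steps: 15. Longest linear sequence: 13 steps (steps 1–6 and 9–15, from dihydro-β-ionone); the dihydrofuran branch has 2 steps.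

**Steps most likely to fail**

1. Step 9. The alkyl ligand may be protonated or fail to migrate (incomplete ate-complex formation, competing decomposition of the lithiated enol ether), so the ring-opening coupling gives little product. The fallback makes the same bond by palladium catalysis; it sets out from 13 and 9 and comes back to the route at 18. Ozonolysis of the enol ether of 13 (O3, CH2Cl2, –78 °C; PPh3) should give the β-formyloxy aldehyde (1S)-1-[(4R)-2,2-dimethyl-1,3-dioxolan-4-yl]-3-oxopropyl formate F1. Ramirez dibromo-olefination (CBr4, PPh3, Zn) would give the 1,1-dibromoalkene (1S)-4,4-dibromo-1-[(4R)-2,2-dimethyl-1,3-dioxolan-4-yl]but-3-en-1-yl formate F2. The alkylzinc made from 9 (t-BuLi, then ZnBr2) is then coupled trans-selectively with F2 (Negishi coupling, Pd(DPEphos)Cl2, THF), leaving the bromine cis to the chain in the (Z)-bromo diene formate F3. Methanolysis (K2CO3, MeOH) frees the (Z)-bromo dienol F4, and copper-catalysed halogen exchange (CuI, NaI, N,N′-dimethylethylenediamine, dioxane, 110 °C) gives 18.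

2. Step 14. Transfer of the sp3 hydroxymethyl group to the hindered, fully substituted vinyl iodide may be slow, allowing protodeiodination or butyl transfer. The fallback sets out from 24 and comes back at 26 without any new isolated compound (F0): a Nozaki–Hiyama–Kishi reaction (CrCl2, cat. NiCl2, monomeric formaldehyde from paraformaldehyde, DMF/THF, rt) turns the vinyl iodide into an alkenylchromium species that adds to formaldehyde with retention of geometry and tolerates the butenolide and silyl ethers.

3. Step 8. Turnover of the molybdenum catalyst may stall through chelation by the dioxolane oxygens, and the acid-labile enol ether may be lost on isolation. The fallback sets out from 12 and comes back at 13: anti-Markovnikov hydroboration–oxidation of the terminal alkyne (dicyclohexylborane, 2 equiv, THF; NaBO3) gives the γ-hydroxy aldehyde as its lactol, (5S)-5-[(4R)-2,2-dimethyl-1,3-dioxolan-4-yl]oxolan-2-ol F5, and mesylation–elimination (MsCl, Et3N, CH2Cl2, reflux) dehydrates it to 13.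

**Further compounds**
F1 | step 9 | (1S)-1-[(4R)-2,2-dimethyl-1,3-dioxolan-4-yl]-3-oxopropyl formate | O=CC[C@H](OC=O)[C@H]1COC(C)(C)O1
F2 | step 9 | (1S)-4,4-dibromo-1-[(4R)-2,2-dimethyl-1,3-dioxolan-4-yl]but-3-en-1-yl formate | BrC(Br)=CC[C@H](OC=O)[C@H]1COC(C)(C)O1
F3 | step 9 | (1S,3Z,7E)-4-bromo analogue of 18 as its formate | CC1=C(CC/C(C)=C/CC/C(Br)=C/C[C@H](OC=O)[C@H]2COC(C)(C)O2)C(C)(C)CC[C@@H]1O[Si](C)(C)C(C)(C)C
F4 | step 9 | (1S,3Z,7E)-4-bromo analogue of 18 | CC1=C(CC/C(C)=C/CC/C(Br)=C/C[C@H](O)[C@H]2COC(C)(C)O2)C(C)(C)CC[C@@H]1O[Si](C)(C)C(C)(C)C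
F0 | step 14 | none | none
F5 | step 8 | (5S)-5-[(4R)-2,2-dimethyl-1,3-dioxolan-4-yl]oxolan-2-ol (anomeric mixture) | OC1CC[C@H](O1)[C@H]2COC(C)(C)O2
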